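**Retrosynthetic overview**

Ring names: the upper flavan unit has rings A (7,8-dioxygenated benzo ring), B (catechol) and C (pyran). The lower unit has rings D (phloroglucinol-type benzo ring), E (catechol) and F (pyran). The last C–C bond joins C4 of ring C to C8 of ring D. A flavan-4-yl cation is captured biomimetically by a benzylated catechin, and the eight benzyl ethers fall at the very end.
Ring F (O1–C2–C3–C4–C4a–C8a) comes from a seven-membered cyclic acetal (O1–C2–O3–C3–C4–C4a–C8a, a 2-aryl-1,3-benzodioxepin-5-one) by a one-atom ring contraction. C2 moves from O3 to C3 and O3 leaves the ring as the 3-OH. The C2–C3 bond and both stereocentres arise together under a chiral Brønsted acid.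
Enabling feature: in ring F, C2 carries both the aryl oxygen O1 and catechol ring E, so it is a latent oxocarbenium carbon. Its neighbour C3 carries oxygen and lies next to C4, which as a temporary ketone makes C3 an enol carbon. The ketone is then reduced away (C=O, then CHOH, then CH2).
Ring C is built separately by known chemistry: chalcone, Juliá–Colonna epoxidation, 6-endo phenol closure to the dihydroflavonol, then borohydride reduction to the flavan-3,4-diol that serves as cation source.
Order of ring formation: seven-membered acetal ring, ring F from it, ring C, then union of the two halves.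

Key step: step 5

Assumption: precedent does not fix the sense of induction of the chiral acid in step 5, so whichever catalyst enantiomer favours the (2R,3R) series is taken.

**Route**

Step 1
Reactants: 1 1-(2,4,6-trihydroxyphenyl)ethanone
Product: 2 1-[2,4-bis(benzyloxy)-6-hydroxyphenyl]ethanone
Conditions: BnBr (2.1 equiv), K2CO3 (2.2 equiv), DMF, 25 °C
Reagents that add atoms: benzyl bromide, BrCc1ccccc1
Why: Williamson ether synthesis in which the para-OH and one ortho-OH are alkylated, while the last ortho-OH is held back by its hydrogen bond to the acetyl carbonyl group.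

Step 2
Reactants: 2 1-[2,4-bis(benzyloxy)-6-hydroxyphenyl]ethanone
Product: 3 1-[2,4-bis(benzyloxy)-6-hydroxyphenyl]-2-hydroxyethanone
Conditions: NaN(SiMe3)2 (2.3 equiv), THF, −78 °C; 2-(phenylsulfonyl)-3-phenyloxaziridine (1.2 equiv), −78 °C; AcOH quench
Reagents that add atoms: 2-(phenylsulfonyl)-3-phenyloxaziridine, O=S(=O)(c1ccccc1)N1OC1c1ccccc1
Why: Davis oxidation in which the phenoxide–enolate dianion attacks the electrophilic oxygen of the N-sulfonyloxaziridine through its only enolisable carbon, which installs the future O3 without touching the electron-rich ring.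

Step 3
Reactants: 4 3,4-bis(benzyloxy)benzaldehyde
Product: 5 1,2-bis(benzyloxy)-4-(dimethoxymethyl)benzene
Conditions: HC(OMe)3 (1.5 equiv), p-TsOH·H2O (1 mol %), MeOH, 25 °C; Et3N quench
Reagents that add atoms: trimethyl orthoformate, COC(OC)OC
Why: Acid-catalysed acetalisation with the orthoester as water scavenger, which turns the aldehyde into a transacetalisation partner that ionises under very mild acid.

Step 4
Reactants: 3 1-[2,4-bis(benzyloxy)-6-hydroxyphenyl]-2-hydroxyethanone; 5 1,2-bis(benzyloxy)-4-(dimethoxymethyl)benzene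
Product: 6 (±)-6,8-bis(benzyloxy)-2-[3,4-bis(benzyloxy)phenyl]-1,3-benzodioxepin-5(4H)-one (seven-membered ring O1–C2–O3–C3H2–C4(=O)–C4a–C8a in flavan numbering)
Conditions: PPTS (5 mol %), toluene (0.02 M), 4 Å MS, 45 °C, MeOH removed under reduced pressure; Et3N quench
Reagents that add atoms: none
Why: Transacetalisation of the kind that gives 1,3-benzodioxins from salicyl alcohols, in which the electron-rich aryl acetal exchanges first with the primary alcohol and then with the neighbouring phenol, removal of methanol drives the closure, and the new acetal centre C2 forms as a racemate that the next step erases.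

Step 5
Reactants: 6 (±)-6,8-bis(benzyloxy)-2-[3,4-bis(benzyloxy)phenyl]-1,3-benzodioxepin-5(4H)-one
Product: 8 (2R,3R)-5,7-bis(benzyloxy)-2-[3,4-bis(benzyloxy)phenyl]-3-hydroxychroman-4-one (tetra-O-benzyltaxifolin; ring E and 3-OH trans), via ring-opened aryloxocarbenium enediol 7 (not isolated)
Conditions: 3,3'-bis(2,4,6-triisopropylphenyl)-1,1'-binaphthyl-2,2'-diyl N-triflylphosphoramide (10 mol %, the enantiomer appropriate for 8), toluene, 5 Å MS, 25 °C
Reagents that add atoms: none
Why: Proposed new method: the chiral acid protonates acetal oxygen O3 of 6 and the C2–O3 bond breaks, which opens the seven-membered ring to the O1-aryl oxocarbenium ion 7 (C2 stabilised by O1 and by the 4-benzyloxy group of ring E) while the freed 2-hydroxyacetyl arm enolises to its enediol, whose C3 then adds to C2, so that C2 has moved from O3 to C3, O3 has left the ring as the 3-OH, and six-membered ring F stands in place of the seven-membered ring. The closest known reaction types are the Petasis–Ferrier rearrangement of cyclic enol acetals, its chiral-phosphate-catalysed aza variant, the Mukaiyama aldol reaction of acetals and additions of enols to oxocarbenium–phosphate ion pairs, and the new element is that the departing acetal oxygen sits on the attacking carbon itself, which makes the event a one-atom ring contraction. Ring F closes in a 6-endo-trig mode at the C2=O1 bond and in a 6-(enolendo) mode at the enediol, both favoured, through a half-chair in which O1, C8a, C4a and C4 stay in the plane of ring D. C2 is set by the chiral phosphoramide anion, which is ion-paired to C2=O1 and hydrogen-bonded to the enediol OH groups and so leaves one face of C2 open, and C3 follows C2 because the half-chair places ring E and the 3-OH both equatorial and because C3, being alpha to the ketone, is corrected to the more stable 2,3-trans isomer by enolisation under the same acid. The step needs productive C2–O3 rather than C2–O1 cleavage (both are reversible and only the O1-bound cation has a carbon nucleophile within reach), attack through C3 and not C4 of the enediol (only C3 attack restores the aryl ketone and gives a six-membered ring), and silence of ring D as a Friedel–Crafts partner (secured by the C4 carbonyl group). No atom is lost, so a racemic acetal assembled only through C–O bonds from two achiral pieces becomes a product that holds the C2–C3 bond, ring F and two defined stereocentres.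

Step 6
Reactants: 8 (2R,3R)-5,7-bis(benzyloxy)-2-[3,4-bis(benzyloxy)phenyl]-3-hydroxychroman-4-one
Product: 9 (2R,3S,4R)-5,7-bis(benzyloxy)-2-[3,4-bis(benzyloxy)phenyl]chromane-3,4-diol (2,3-trans-3,4-trans)
Conditions: NaBH4, THF/EtOH, 0 °C
Reagents that add atoms: none
Why: Borohydride reduction of the ketone, in which axial hydride delivery to the half-chair with ring E and 3-OH equatorial should give the all-equatorial 3,4-trans diol, a centre that the next step removes again.

Step 7
Reactants: 9 (2R,3S,4R)-5,7-bis(benzyloxy)-2-[3,4-bis(benzyloxy)phenyl]chromane-3,4-diol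
Product: 10 (2R,3S)-5,7-bis(benzyloxy)-2-[3,4-bis(benzyloxy)phenyl]chroman-3-ol (5,7,3',4'-tetra-O-benzyl-(+)-catechin)
Conditions: Et3SiH (3 equiv), CF3CO2H (0.2 equiv), CH2Cl2, −40 to −10 °C, slow addition of 9
Reagents that add atoms: none
Why: Ionic hydrogenation in which the 4-OH, benzylic to a ring with three oxygen donors (O1, 5-O, 7-O), ionises under catalytic acid far more easily than the O1–C2 bond and the cation takes hydride from the excess silane before it can meet another ring D, so C2 and C3 stay untouched.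

Step 8
Reactants: 11 1-(2,3,4-trihydroxyphenyl)ethanone
Product: 12 1-[3,4-bis(benzyloxy)-2-hydroxyphenyl]ethanone
Conditions: BnBr (2.1 equiv), K2CO3 (2.2 equiv), DMF, 25 °C
Reagents that add atoms: benzyl bromide, BrCc1ccccc1
Why: Williamson ether synthesis in which the 3-OH and 4-OH react while the 2-OH is held back by its hydrogen bond to the acetyl carbonyl group.

Step 9
Reactants: 12 1-[3,4-bis(benzyloxy)-2-hydroxyphenyl]ethanone
Product: 13 1-[3,4-bis(benzyloxy)-2-(methoxymethoxy)phenyl]ethanone
Conditions: MOMCl (1.5 equiv), K2CO3, acetone, reflux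
Reagents that add atoms: chloromethyl methyl ether, COCCl
Why: O-alkylation of the chelated phenoxide to the methoxymethyl ether, which keeps the later chalcone from closing to a flavanone and lets it survive basic peroxide.

Step 10
Reactants: 13 1-[3,4-bis(benzyloxy)-2-(methoxymethoxy)phenyl]ethanone; 4 3,4-bis(benzyloxy)benzaldehyde
Product: 14 (E)-1-[3,4-bis(benzyloxy)-2-(methoxymethoxy)phenyl]-3-[3,4-bis(benzyloxy)phenyl]prop-2-en-1-one
Conditions: KOH (aq), EtOH, 25 °C
Reagents that add atoms: none
Why: Claisen–Schmidt condensation of a methyl ketone with a non-enolisable aldehyde, whose E1cB dehydration gives the conjugated (E)-enone.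

Step 11
Reactants: 14 (E)-1-[3,4-bis(benzyloxy)-2-(methoxymethoxy)phenyl]-3-[3,4-bis(benzyloxy)phenyl]prop-2-en-1-one
Product: 15 [3,4-bis(benzyloxy)-2-(methoxymethoxy)phenyl]{(2R,3S)-3-[3,4-bis(benzyloxy)phenyl]oxiran-2-yl}methanone (trans-epoxide, alpha carbon R, beta carbon S)
Conditions: poly-L-leucine, urea·H2O2, DBU, THF, 25 °C
Reagents that add atoms: hydrogen peroxide (as its urea adduct), OO
Why: Juliá–Colonna epoxidation in which the helical poly-L-leucine binds hydroperoxide and enone and delivers oxygen to one enone face, which by the established sense for chalcones sets the alpha carbon R and the beta carbon S.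

Step 12
Reactants: 15 [3,4-bis(benzyloxy)-2-(methoxymethoxy)phenyl]{(2R,3S)-3-[3,4-bis(benzyloxy)phenyl]oxiran-2-yl}methanone
Product: 16 (2R,3R)-7,8-bis(benzyloxy)-2-[3,4-bis(benzyloxy)phenyl]-3-hydroxychroman-4-one (ring B and 3-OH trans)
Conditions: HCl (1.25 M in MeOH), THF, 45 °C
Reagents that add atoms: none
Why: Acid removes the methoxymethyl group and the freed phenol opens the epoxide at the benzylic carbon (6-endo-tet, activated by ring B) with inversion while the alpha C–O bond is kept, a known closure of chalcone epoxides that fixes C3 by retention and C2 as trans to it.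

Step 13
Reactants: 16 (2R,3R)-7,8-bis(benzyloxy)-2-[3,4-bis(benzyloxy)phenyl]-3-hydroxychroman-4-one
Product: 17 (2R,3S,4R)-7,8-bis(benzyloxy)-2-[3,4-bis(benzyloxy)phenyl]chromane-3,4-diol (2,3-trans-3,4-trans)
Conditions: NaBH4, THF/EtOH, 0 °C
Reagents that add atoms: none
Why: Borohydride reduction with axial hydride delivery to the half-chair should give the all-equatorial diol, whose C4 configuration is of no consequence because this centre ionises in the next step.

Step 14
Reactants: 17 (2R,3S,4R)-7,8-bis(benzyloxy)-2-[3,4-bis(benzyloxy)phenyl]chromane-3,4-diol; 10 (2R,3S)-5,7-bis(benzyloxy)-2-[3,4-bis(benzyloxy)phenyl]chroman-3-ol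
Product: 18 (2R,3S,4S)-7,8-bis(benzyloxy)-2-[3,4-bis(benzyloxy)phenyl]-4-{(2R,3S)-5,7-bis(benzyloxy)-2-[3,4-bis(benzyloxy)phenyl]-3-hydroxychroman-8-yl}chroman-3-ol (octa-O-benzyl dimer, 3,4-trans, 4α→8 link)
Conditions: 10 (3 equiv), Sc(OTf)3 (10 mol %), 4 Å MS, CH2Cl2, −20 to 0 °C, slow addition of 17
Reagents that add atoms: none
Why: Biomimetic Friedel–Crafts alkylation in which the Lewis acid ionises the 4-OH to the cation stabilised by O1 and the 7-benzyloxy group, C8 of ring D (less hindered than C6, which lies between two benzyloxy groups) attacks from the face opposite the 3-OH and so sets C4 as 3,4-trans (S), and the excess of 10 holds back further chain growth.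

Step 15
Reactants: 18 octa-O-benzyl dimer
Product: 19 (2R,3S,4S)-2-(3,4-dihydroxyphenyl)-4-[(2R,3S)-2-(3,4-dihydroxyphenyl)-3,5,7-trihydroxychroman-8-yl]chromane-3,7,8-triol (target)
Conditions: H2 (1 atm), Pd(OH)2/C, THF/MeOH/H2O, 25 °C
Reagents that add atoms: none
Why: Hydrogenolysis of the eight primary benzyl ethers, which under one atmosphere at room temperature is much faster than cleavage of the hindered secondary O1–C2 and C4–C8 bonds, so no stereocentre is touched.

**Compound list**

1 | 1-(2,4,6-trihydroxyphenyl)ethanone | CC(=O)c1c(O)cc(O)cc1O | starting material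
2 | 1-[2,4-bis(benzyloxy)-6-hydroxyphenyl]ethanone | CC(=O)c1c(O)cc(OCc2ccccc2)cc1OCc1ccccc1 | intermediate
3 | 1-[2,4-bis(benzyloxy)-6-hydroxyphenyl]-2-hydroxyethanone | OCC(=O)c1c(O)cc(OCc2ccccc2)cc1OCc1ccccc1 | intermediate
4 | 3,4-bis(benzyloxy)benzaldehyde | O=Cc1ccc(OCc2ccccc2)c(OCc2ccccc2)c1 | starting material
5 | 1,2-bis(benzyloxy)-4-(dimethoxymethyl)benzene | COC(OC)c1ccc(OCc2ccccc2)c(OCc2ccccc2)c1 | intermediate
6 | (±)-6,8-bis(benzyloxy)-2-[3,4-bis(benzyloxy)phenyl]-1,3-benzodioxepin-5(4H)-one (racemic at the acetal carbon) | O=C1COC(c2ccc(OCc3ccccc3)c(OCc3ccccc3)c2)Oc2cc(OCc3ccccc3)cc(OCc3ccccc3)c21 | intermediate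
7 | ring-opened aryloxocarbenium enediol cation (ion pair with the chiral phosphoramide anion) | OC=C(O)c1c(OCc2ccccc2)cc(OCc2ccccc2)cc1[O+]=Cc1ccc(OCc2ccccc2)c(OCc2ccccc2)c1 | intermediate
8 | (2R,3R)-5,7-bis(benzyloxy)-2-[3,4-bis(benzyloxy)phenyl]-3-hydroxychroman-4-one | c1(OCc2ccccc2)cc(OCc2ccccc2)c2c(c1)O[C@H](c1ccc(OCc3ccccc3)c(OCc3ccccc3)c1)[C@@H](O)C2=O | intermediate
9 | (2R,3S,4R)-5,7-bis(benzyloxy)-2-[3,4-bis(benzyloxy)phenyl]chromane-3,4-diol | c1(OCc2ccccc2)cc(OCc2ccccc2)c2c(c1)O[C@H](c1ccc(OCc3ccccc3)c(OCc3ccccc3)c1)[C@@H](O)[C@@H]2O | intermediate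
10 | (2R,3S)-5,7-bis(benzyloxy)-2-[3,4-bis(benzyloxy)phenyl]chroman-3-ol | c1(OCc2ccccc2)cc(OCc2ccccc2)c2c(c1)O[C@H](c1ccc(OCc3ccccc3)c(OCc3ccccc3)c1)[C@@H](O)C2 | intermediate
11 | 1-(2,3,4-trihydroxyphenyl)ethanone | CC(=O)c1ccc(O)c(O)c1O | starting material
12 | 1-[3,4-bis(benzyloxy)-2-hydroxyphenyl]ethanone | CC(=O)c1ccc(OCc2ccccc2)c(OCc2ccccc2)c1O | intermediate
13 | 1-[3,4-bis(benzyloxy)-2-(methoxymethoxy)phenyl]ethanone | CC(=O)c1ccc(OCc2ccccc2)c(OCc2ccccc2)c1OCOC | intermediate
14 | (E)-1-[3,4-bis(benzyloxy)-2-(methoxymethoxy)phenyl]-3-[3,4-bis(benzyloxy)phenyl]prop-2-en-1-one | O=C(/C=C/c1ccc(OCc2ccccc2)c(OCc2ccccc2)c1)c1ccc(OCc2ccccc2)c(OCc2ccccc2)c1OCOC | intermediate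
15 | [3,4-bis(benzyloxy)-2-(methoxymethoxy)phenyl]{(2R,3S)-3-[3,4-bis(benzyloxy)phenyl]oxiran-2-yl}methanone | O=C(c1ccc(OCc2ccccc2)c(OCc2ccccc2)c1OCOC)[C@@H]1O[C@H]1c1ccc(OCc2ccccc2)c(OCc2ccccc2)c1 | intermediate
16 | (2R,3R)-7,8-bis(benzyloxy)-2-[3,4-bis(benzyloxy)phenyl]-3-hydroxychroman-4-one | c1(OCc2ccccc2)c(OCc2ccccc2)ccc2c1O[C@H](c1ccc(OCc3ccccc3)c(OCc3ccccc3)c1)[C@@H](O)C2=O | intermediate
17 | (2R,3S,4R)-7,8-bis(benzyloxy)-2-[3,4-bis(benzyloxy)phenyl]chromane-3,4-diol | c1(OCc2ccccc2)c(OCc2ccccc2)ccc2c1O[C@H](c1ccc(OCc3ccccc3)c(OCc3ccccc3)c1)[C@@H](O)[C@@H]2O | intermediate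
18 | octa-O-benzyl dimer, (2R,3S,4S) upper unit linked 4α→8 to (2R,3S) lower unit | O(Cc5ccccc5)c1ccc([C@H]2Oc3c(ccc(OCc5ccccc5)c3OCc5ccccc5)[C@@H](c3c(OCc5ccccc5)cc(OCc5ccccc5)c4c3O[C@H](c3ccc(OCc5ccccc5)c(OCc5ccccc5)c3)[C@@H](O)C4)[C@@H]2O)cc1OCc5ccccc5 | intermediate
19 | (2R,3S,4S)-2-(3,4-dihydroxyphenyl)-4-[(2R,3S)-2-(3,4-dihydroxyphenyl)-3,5,7-trihydroxychroman-8-yl]chromane-3,7,8-triol | Oc1ccc([C@H]2Oc3c(ccc(O)c3O)[C@@H](c3c(O)cc(O)c4c3O[C@H](c3ccc(O)c(O)c3)[C@@H](O)C4)[C@@H]2O)cc1O | target

**Totals and risks**

Total step count: 15.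
Longest linear sequence: 8 steps (steps 1, 2, 4, 5, 6, 7, 14, 15; the upper branch, steps 8 to 15, is equally long).

Steps most likely to fail:

1. Step 5.
- What may go wrong: the hydroxyacetyl arm may enolise too slowly under the chiral acid, so that the acetal only opens and recloses or is hydrolysed by traces of water. The ion pair may also give poor facial selectivity at C2.
- Fallback: it sets out from 6 and comes back at 8, and it keeps the ring contraction but runs it with textbook reaction types.
- KN(SiMe3)2 and t-BuMe2SiCl in THF at −78 °C convert 6 into the cyclic tert-butyldimethylsilyl enol ether F1.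
- Catalytic Me3SiOTf in CH2Cl2 at −78 °C then ionises the acetal, and the preformed enol silane closes ring F as an intramolecular Mukaiyama aldol reaction of an acetal.
- Work-up with 1 M HCl in THF gives the racemic trans-dihydroflavonol F2.
- F2 is separated on a preparative chiral stationary phase (cellulose tris(3,5-dimethylphenylcarbamate)). Its (2R,3R)-enantiomer is 8.

2. Step 4.
- What may go wrong: the closure may stall at the open mixed acetal because the chelated phenol is a weak nucleophile. Heating with acid may also start an unselective ring contraction too early.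
- Fallback: it sets out from 3 (with aldehyde 4) and comes back at 6, and it replaces the equilibrium exchange by an irreversible silyl-transfer acetalisation.
- Me3SiCl and imidazole in CH2Cl2 give the bis(trimethylsilyl) ether F3.
- F3 reacts with 4 and catalytic Me3SiOTf in CH2Cl2 at −78 °C. The two silyl groups take up the aldehyde oxygen, and the cold, aprotic medium leaves the ketone arm unenolised.

3. Step 14.
- What may go wrong: poor facial selectivity at the C4 cation (formation of the 4β epimer), competing attack through C6 of ring D, or further alkylation of the product.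
- Fallback: it sets out from 17 and comes back at 18, and it relies on neighbouring-group participation.
- Ac2O in pyridine gives the 3,4-diacetate F4.
- Catalytic Me3SiOTf in CH2Cl2 at −78 °C ionises only the benzylic 4-acetate. The 3-acetoxy group bridges to C4 as a dioxolanylium ion on the face of the 3-oxygen, so 10 can attack only from the opposite face. This gives the upper-unit 3-O-acetyl octabenzyl dimer F5.
- K2CO3 in MeOH/THF removes the acetate and gives 18.

**Further compounds**

F1 | step 5 | (±)-6,8-bis(benzyloxy)-2-[3,4-bis(benzyloxy)phenyl]-5-(tert-butyldimethylsilyloxy)-1,3-benzodioxepine | CC(C)(C)[Si](C)(C)OC1=COC(c2ccc(OCc3ccccc3)c(OCc3ccccc3)c2)Oc2cc(OCc3ccccc3)cc(OCc3ccccc3)c21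
F2 | step 5 | (±)-trans-5,7-bis(benzyloxy)-2-[3,4-bis(benzyloxy)phenyl]-3-hydroxychroman-4-one (racemate, both enantiomers written) | c1(OCc2ccccc2)cc(OCc2ccccc2)c2c(c1)O[C@H](c1ccc(OCc3ccccc3)c(OCc3ccccc3)c1)[C@@H](O)C2=O.c1(OCc2ccccc2)cc(OCc2ccccc2)c2c(c1)O[C@@H](c1ccc(OCc3ccccc3)c(OCc3ccccc3)c1)[C@H](O)C2=O
F3 | step 4 | 1-[2,4-bis(benzyloxy)-6-(trimethylsilyloxy)phenyl]-2-(trimethylsilyloxy)ethanone | C[Si](C)(C)OCC(=O)c1c(O[Si](C)(C)C)cc(OCc2ccccc2)cc1OCc1ccccc1
F4 | step 14 | (2R,3R,4R)-7,8-bis(benzyloxy)-2-[3,4-bis(benzyloxy)phenyl]chromane-3,4-diyl diacetate | c1(OCc2ccccc2)c(OCc2ccccc2)ccc2c1O[C@H](c1ccc(OCc3ccccc3)c(OCc3ccccc3)c1)[C@@H](OC(C)=O)[C@@H]2OC(C)=O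
F5 | step 14 | octa-O-benzyl dimer 18 as the 3-O-acetate of its upper unit | O(Cc5ccccc5)c1ccc([C@H]2Oc3c(ccc(OCc5ccccc5)c3OCc5ccccc5)[C@@H](c3c(OCc5ccccc5)cc(OCc5ccccc5)c4c3O[C@H](c3ccc(OCc5ccccc5)c(OCc5ccccc5)c3)[C@@H](O)C4)[C@@H]2OC(C)=O)cc1OCc5ccccc5
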